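In a one-step world the substrate would simply react with the first nucleophile, and more nucleophile would mean a faster loss. I took the settings one after the other to test that on these runs, although Monday's and Wednesday's differ in substrate as well as first nucleophile, and Friday's differs from both in temperature and first nucleophile.

in all of them: second nucleophile 0.153 M

| run | substrate | first nucleophile | temperature | remark | time |
|---|---|---|---|---|---|
| Monday's | 0.051 M | 0.025 M | −15 °C | run made earlier |  |
| Friday's | 0.051 M | 0.10 M | 5 °C | run made earlier |  |
| Wednesday's | 0.076 M | 0.051 M | −15 °C | run made earlier |  |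
| green | 0.051 M | 0.0510 M | 0 °C |  | 40 min |
| teal | 0.051 M | 0.0510 M | 10 °C |  | 40 min |

| run | time / min | target / % | substrate / % | side product / % | other capture product / % |
|---|---|---|---|---|---|
| Monday's | 4.00 | 1.0 | 99.0 | 0 | 0.3 |
| Monday's | 12.0 | 1.6 | 98.2 | 0 | 1.0 |
| Monday's | 25.0 | 2.7 | 95.1 | 0.6 | 2.3 |
| Monday's | 30.0 | 2.1 | 94.3 | 0.1 | 2.6 |
| Monday's | 50.0 | 2.8 | 90.7 | 1.2 | 5.2 |
| Monday's | 60.0 | 3.8 | 89.0 | 0.2 | 6.1 |
| Monday's | 80.0 | 5.2 | 86.6 | 0.5 | 8.4 |
| Friday's | 3.00 | 7.5 | 91.2 | 0.7 | 2.2 |
| Friday's | 5.00 | 10.8 | 84.5 | 1.2 | 3.4 |
| Friday's | 8.00 | 17.7 | 77.7 | 1.7 | 6.2 |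
| Friday's | 12.0 | 22.0 | 67.2 | 2.3 | 7.4 |
| Friday's | 15.0 | 26.7 | 60.6 | 3.1 | 8.6 |
| Friday's | 25.0 | 37.1 | 42.4 | 8.7 | 13.6 |
| Friday's | 40.0 | 45.5 | 23.6 | 12.5 | 16.5 |
| Wednesday's | 15.0 | 1.7 | 97.2 | 0.5 | 0.7 |
| Wednesday's | 30.0 | 3.1 | 94.3 | 0.4 | 2.4 |
| Wednesday's | 50.0 | 4.4 | 90.8 | 1.2 | 3.1 |
| Wednesday's | 60.0 | 5.6 | 89.1 | 1.7 | 3.8 |
| Wednesday's | 80.0 | 6.4 | 84.3 | 2.2 | 4.8 |

(standard deviation of a reading: 0.5 percentage points)

- in percentages every species weighs as the substrate in it: one side product counts as two

* which of these there is most of at the end, counted by the substrate in it, green (substrate / side product / other capture product / target)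
* which of these there is most of at the end, counted by the substrate in it, teal (substrate / side product / other capture product / target)
* the largest of these amounts at the end, in percent of the substrate charged, green
* the largest of these amounts at the end, in percent of the substrate charged, teal

1. First nucleophile. By hand, twice the charge should double k, the first-order constant of substrate loss. But at the same temperature k was 0.00180 min⁻¹ in Monday's run and 0.00213 min⁻¹ in Wednesday's, less than double. So I assumed a rate-limiting step in which the substrate gives a short-lived intermediate, with the nucleophiles sharing it afterwards.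

2. Temperature. Friday's run gave 0.0361 min⁻¹. Taking ln k as straight in temperature between Wednesday's and Friday's runs, I got 0.0178 min⁻¹ for green and 0.0732 min⁻¹ for teal. That leaves 49.1% substrate in green and 5.35% in teal.

3. The two nucleophiles. With the intermediate at steady state, its concentration cancels from the ratio of the two captures. I counted half of each side product reading as former target, since one side product counts as two. Friday's last reading, with each nucleophile at its mean level, gives 51.8% target made and 5.38. This s is the selectivity factor: target made over other capture product made, per unit of [first nucleophile]/[second nucleophile].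

4. Green and teal. At the charge the ratio is 1.79. In green, target made stays near 32.7%, below the substrate left. In teal, using the mean levels from a first pass, the ratio falls to 1.32, still above one. Friday's share lost to side product then leaves target near 47.4%.

The forecast named substrate for green at 49.5% and target for teal at 41%, the teal figure resting on its words "the ratio falls from about 1.5 to 1"; my teal target stood higher.

    substrate ⇌ intermediate (K = 0.236, k = 0.0164 min⁻¹, Ea = 86.0 kJ mol⁻¹, ΔH = −49.0 kJ mol⁻¹)
    first nucleophile + intermediate → target (k = 1200 M⁻¹ min⁻¹, Ea = 47.0 kJ mol⁻¹)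
    second nucleophile + intermediate → other capture product (k = 240 M⁻¹ min⁻¹, Ea = 46.0 kJ mol⁻¹)
    substrate + target → side product (k = 0.175 M⁻¹ min⁻¹, Ea = 42.0 kJ mol⁻¹)
    (constants at 0 °C)

Green ended with substrate largest at 49.3%, and teal with target at 43.9%. Teal's made target over other capture product reads 1.31, against my 1.32. The neighbour is teal with 0.38 M of second nucleophile. There s gives a ratio of 0.722 at the charge, below one, so the other capture product should lead. Its end reads 0.585, with 29.0% target against 56.2% other capture product.

All runs come from a simulation with made-up constants.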